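## Analysis of the target

The target is an open-chain oligoester of four hydroxy acids. From the free-hydroxyl end these are (S)-3-hydroxybutanoic acid, (R)-3-hydroxybutanoic acid, 2,4-dihydroxy-6-[(R)-2-hydroxypropyl]benzoic acid and (R)-3,4-dihydroxybutanoic acid, joined through three esters of secondary oxygens and ending in a free carboxylic acid. The only ring is the benzene ring, with the carboxyl at C1, hydroxyls at C2 and C4 and the side chain at C6. The four stereocentres are isolated carbinol carbons separated by ester links, so none can direct another and each must come from an enantiopure building block; three are (R) and the terminal one is (S). The sensitive groups are: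

- two β-acyloxy esters and one β-acyloxy acid, which lose carboxylate under base;
- a benzoate on a secondary oxygen next to a free primary hydroxyl, which can migrate;
- a 4-hydroxy acid, which can lactonise;
- the ortho pair of carboxyl and 2-oxypropyl chain, which closes to a six-membered lactone whenever the side-chain oxygen is free.

The synthesis is hard because four carboxyl groups of the same kind must be joined in a fixed order with no step that relies on selective hydrolysis, and because the benzoic acid is flanked by two ortho substituents. The strategy rests on one repeated pattern. In the inner unit O–C(=O)–CH2–CH(CH3)–O, in the terminal unit, and in the side chain C6–CH2–CH(CH3)–O, the atoms CH2–CH(CH3)–O are those of propylene oxide, extended at CH2 by one carbon (a carbonyl carbon or ring carbon C6). The unit O–CH(CH2OH)–CH2–C(=O) is likewise a glycidyl ether plus one carbonyl carbon.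

## Retrosynthetic reasoning

**17 to 16.** All five free hydroxyl and carboxyl functions of 17 are masked in 16 as O-benzyl groups (two aryl ethers, two alkyl ethers, one ester). The last step therefore cuts only O–CH2Ph bonds by hydrogenolysis. Base, hot acid and hydrolysis are all excluded at this stage by the groups listed above.

**16 to 12 and 14.** The benzoate C(=O)–O bond is cut. This keeps the monoacylated diol and the future free acid, both carried by 14, out of every earlier step. The forward reaction must acylate a secondary hydroxyl with a di-ortho-substituted aroyl group with retention at the carbinol carbon; acid chloride 15 is the acyl donor. Alcohol 14 is cut at its ester bond and its C1–C2 bond into epoxide 13 and 5, the same cobalt chemistry run with the esterifying alcohol in large excess.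

**12 to 11 to 9.** The bond from ring C1 to the carboxyl carbon is cut. A carboxyl derivative cannot sit ortho to a side chain with a free oxygen, so the side-chain oxygen must already be acylated when the carboxyl carbon arrives. The carbon therefore enters late, by electrophilic formylation of 9 (through iminium salt 10) at the position ortho to the side chain and para to a benzyloxy group, followed by oxidation of 11.

**9 to 8 to 6, 7 and 5.** After removal of the O-benzyl group from the terminal hydroxyl, the terminal unit of 8 is cut at its ester C–O bond and its CH2–C(=O) bond. This leads to 6, epoxide 7 and 5. No β-oxygenated acid is activated, and the hydroxyl set free is the one to be protected.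

**6 to 4, 2 and 5.** This is the key disconnection. The ester C–O bond and the CH2–C(=O) bond of the inner unit are cut together, giving alcohol 4, epoxide 2 and 5. The forward step must open 2 at CH2, insert 5, and pass the acyl group to the hydroxyl of 4 with only a small excess of that alcohol.

**4 to 1 and 2.** The aryl–CH2 bond is cut. The aryl group of 1 is made nucleophilic as Grignard reagent 3 and opens a second molecule of 2 at CH2. The side-chain stereocentre thus comes from the same epoxide as the inner unit.

## Alternatives that were turned down

**Alternative 1:** The inner and terminal units of 8 have opposite configurations, so their head-to-tail cyclic dimer is achiral. This leads back to the meso diolide A2, and removal of both ring oxygens leads to the centrosymmetric trans-dione A1.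
- Forward key step: a buffered peracid would insert oxygen twice into A1, each time with migration of the methyl-bearing carbon with retention, expanding the six-membered ring to the eight-membered A2. Opening A2 with 4 would give 8.
- For it: two units and both their stereocentres come from one achiral ring without enantiopure three- or four-carbon building blocks. Ring opening frees exactly one hydroxyl, so over-insertion, the main selectivity problem of the chosen route, cannot occur. On that point it is stronger.
- Against it: the two ester carbonyls of A2 are enantiotopic, and the only chiral information is the remote carbinol centre of 4. The opening should therefore give 8 together with its isomer of inverted unit order, which differs only at remote centres and would be hard to separate. In addition, the second oxygen insertion acts on a β-acyloxy ketone that can eliminate, A1 epimerises to its chiral cis isomer, and opening an eight-membered dilactone with a secondary alkoxide invites elimination in the product.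
- Comparison: the chosen strategy takes each centre from an enantiopure epoxide and never has to choose between diastereomers.

**Alternative 2:** The benzene ring is cut at C1–C2 and C5–C6. C1 and C6 come from the triple bond of the alkynoate A4, which already carries both ester arms; C2 to C5 with both phenol oxygens come from the diene A3.
- Forward key step: the terminal CH2 of A3 would add to the β-carbon and its acetal carbon to the α-carbon of A4. The adduct would aromatise on mild acidic work-up, by loss of its methoxy and silyl groups, to the free resorcylate A5.
- For it: the ring substitution pattern is fixed by polarity, and the aryl ester exists before the ring does. It is therefore stronger than the chosen route on both of its late risks, the regiochemistry of step 5 and the hindered esterification of step 8. The phenols emerge free and only three benzyl groups remain.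
- Against it: β-alkyl alkynoates are poor partners for such dienes and need heat or a Lewis acid, under which A3 decomposes. The propargylic CH2 of A4 lies between the ynoate and an acyloxy-bearing carbon, so isomerisation to an allene and loss of the acyloxy group threaten. The whole chain is at stake in the last carbon–carbon bond formation.
- Comparison: the length is similar, but the chosen route places its uncertain step second, on cheap materials.

**Alternative 3:** The ring-to-carbonyl bond at C1 and the ring-to-CH2 bond at C6 are traced to an aryne. The benzocyclobutenone A9, opened at its carbonyl by an oxygen nucleophile, gives a benzoate with an ortho CH2 group. A9 comes from the aryne A6, released from the iodo triflate A7, and the ketene silyl acetal A8.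
- Forward key step: an alkyllithium would convert A7 into A6. The nucleophilic carbon of A8 would add to the aryne carbon remote from the neighbouring benzyloxy group, and [2+2] closure and hydrolysis would give A9 as both epimers at C8.
- For it: regiochemistry is set by the alkoxy group next to the aryne, and the carboxyl carbon and side chain arrive together. Strain-driven opening could in principle form the hindered ester without acyl substitution at a hindered acid, which would be stronger than step 8.
- Against it: A7 takes several steps. A8 derives from a β-silyloxy ester enolate that tends to eliminate. The opening would need the alkoxide of an alcohol like 14, which would itself eliminate, so in practice hydroxide would be used and the hindered esterification returns. After opening, the side chain carries a silyl ether that must be exchanged for the diester chain next to the ortho carboxyl group, the arrangement that lactonises once the oxygen is free.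
- Comparison: the chosen route acylates the side-chain oxygen before the carboxyl carbon exists and is shorter.

Key step: step 2

## Route

Remark: in steps 2 and 3 the alcohol is used in 1.5-fold excess over the epoxide and the unreacted part is recovered; bromide 1 and epoxides 2, 7 and 13 are taken as purchased, the epoxides enantiopure.

Step 1
Reactants: 1 1-bromo-3,5-bis(benzyloxy)benzene; 2 (R)-propylene oxide
Product: 4 (R)-1-[3,5-bis(benzyloxy)phenyl]propan-2-ol, via arylmagnesium bromide 3 (not isolated)
Conditions: Mg, I2 (cat.), THF, 50 °C; then CuI (10 mol%), 2, −30 → 0 °C; aq NH4Cl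
Reagents that add atoms: magnesium, [Mg] (held only in 3)
Why: Copper-catalysed opening of a terminal epoxide by an aryl Grignard reagent, an SN2 attack at the unsubstituted CH2 carbon. The C–O bond at the stereocentre is not touched, so (R)-2 should give (R)-4; CuI suppresses opening by bromide.

Step 2
Reactants: 4 (R)-1-[3,5-bis(benzyloxy)phenyl]propan-2-ol; 2 (R)-propylene oxide; 5 carbon monoxide
Product: 6 (R)-1-[3,5-bis(benzyloxy)phenyl]propan-2-yl (R)-3-hydroxybutanoate
Conditions: Co2(CO)8 (5 mol%), 3-hydroxypyridine (10 mol%), CO (40 bar), THF (about 2 M in 4), 60 °C; 4 (1.5 equiv), 2 (1.0 equiv) added by pump over 6 h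
Reagents that add atoms: none
Why: Proposed new method: Co2(CO)8 (zerovalent cobalt) is converted by the pyridine base into tetracarbonylcobaltate [Co(CO)4]− (cobalt in the oxidation state minus one) and the acidic hydride HCo(CO)4; the hydride or the pyridinium ion hydrogen-bonds to the oxygen of 2, the cobaltate opens the activated epoxide by backside attack at the unsubstituted CH2 carbon, 5 inserts into the new alkyl–cobalt bond of the monovalent cobalt alkyl, and the acyl group passes to the hydroxyl of 4, directly or through an N-acylpyridinium ion formed with 3-hydroxypyridine, which returns HCo(CO)4. The closest known reaction type is the Co2(CO)8/3-hydroxypyridine-catalysed methoxycarbonylation of terminal epoxides to β-hydroxy esters with retention, which uses a primary alcohol in large excess; here a secondary alcohol is present in only 1.5-fold excess, so the acyl transfer is the untested part. No ring is closed. No stereocentre is created: the bond broken in 2 is CH2–O, so its methyl-bearing carbon keeps the (R) configuration, and the carbinol centre of 4 is acylated with retention. Two skeletal bonds form, CH2–C(=O) and C(=O)–O. The step needs opening at CH2 only, which the size and softness of the cobaltate and the absence of a strong Lewis acid should secure, and it needs the hydroxyl of 4 to be chosen over the new hydroxyl of 6, which the excess of 4, the low stationary concentration of 2 and the weaker nucleophilicity of the internally hydrogen-bonded β-hydroxy ester hydroxyl should secure. The benzyl ethers and the arene should be inert to the carbonylcobalt species at 60 °C.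

Step 3
Reactants: 6 (R)-1-[3,5-bis(benzyloxy)phenyl]propan-2-yl (R)-3-hydroxybutanoate; 7 (S)-propylene oxide; 5 carbon monoxide
Product: 8 (R)-1-[3,5-bis(benzyloxy)phenyl]propan-2-yl (R)-3-{[(S)-3-hydroxybutanoyl]oxy}butanoate
Conditions: Co2(CO)8 (5 mol%), 3-hydroxypyridine (10 mol%), CO (40 bar), THF, 60 °C; 6 (1.5 equiv), 7 (1.0 equiv) added by pump over 6 h
Reagents that add atoms: none
Why: Proposed new method: the catalytic cycle of step 2 (cobaltate opening of 7 at CH2, insertion of 5, acyl transfer) now ends on the less nucleophilic hydroxyl of the β-hydroxy ester 6; the closest known reaction types are the cobalt-catalysed methoxycarbonylation of epoxides and the Co2(CO)8/3-hydroxypyridine-catalysed alternating copolymerisation of propylene oxide with carbon monoxide, which shows that ester links between 3-hydroxybutanoate units form and persist under this catalyst. The (S) centre of 7 is not touched, and keeping 7 limiting should hold the chain at one added unit.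

Step 4
Reactants: 8 (R)-1-[3,5-bis(benzyloxy)phenyl]propan-2-yl (R)-3-{[(S)-3-hydroxybutanoyl]oxy}butanoate
Product: 9 (R)-1-[3,5-bis(benzyloxy)phenyl]propan-2-yl (R)-3-{[(S)-3-(benzyloxy)butanoyl]oxy}butanoate
Conditions: BnOC(=NH)CCl3 (1.5 equiv), TfOH (5 mol%), CH2Cl2/cyclohexane, 0 °C → rt
Reagents that add atoms: benzyl 2,2,2-trichloroacetimidate, N=C(OCc1ccccc1)C(Cl)(Cl)Cl
Why: Acid-catalysed O-benzylation with a trichloroacetimidate, the usual way to benzylate β-hydroxy esters because it avoids the base that would cause elimination in the β-acyloxy ester. The hydroxyl should trap the benzyl cation equivalent faster than the dialkoxyarene does.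

Step 5
Reactants: 9 (R)-1-[3,5-bis(benzyloxy)phenyl]propan-2-yl (R)-3-{[(S)-3-(benzyloxy)butanoyl]oxy}butanoate
Product: 11 (R)-1-[3,5-bis(benzyloxy)-2-formylphenyl]propan-2-yl (R)-3-{[(S)-3-(benzyloxy)butanoyl]oxy}butanoate, via aryl iminium chloride 10 (not isolated)
Conditions: POCl3 (1.5 equiv), DMF, 0 → 50 °C; then aq NaOAc, rt
Reagents that add atoms: N,N-dimethylformamide, CN(C)C=O (formyl carbon, and the dimethyliminium group of 10); water, O (carbonyl oxygen of 11); phosphoryl chloride, O=P(Cl)(Cl)Cl (only the chloride of 10)
Why: Vilsmeier–Haack formylation of a 5-alkylresorcinol diether. The two equivalent positions ortho to the side chain and para to a benzyloxy group should be preferred over the position between the two benzyloxy groups, and the iminium group then deactivates the ring against a second attack. Esters and benzyl ethers are inert to the chloroiminium reagent.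

Step 6
Reactants: 11 (R)-1-[3,5-bis(benzyloxy)-2-formylphenyl]propan-2-yl (R)-3-{[(S)-3-(benzyloxy)butanoyl]oxy}butanoate
Product: 12 2,4-bis(benzyloxy)-6-[(R)-2-({(R)-3-{[(S)-3-(benzyloxy)butanoyl]oxy}butanoyl}oxy)propyl]benzoic acid
Conditions: NaClO2, NaH2PO4, 2-methyl-2-butene, t-BuOH/THF/H2O, 0 °C → rt
Reagents that add atoms: sodium chlorite, [Na+].[O-]Cl=O
Why: Pinnick oxidation at buffered, weakly acidic pH, which leaves the β-acyloxy esters and all stereocentres alone. The alkene scavenger removes hypochlorous acid before it can chlorinate the electron-rich ring.

Step 7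
Reactants: 13 (R)-benzyl glycidyl ether; 5 carbon monoxide
Product: 14 benzyl (R)-4-(benzyloxy)-3-hydroxybutanoate
Conditions: Co2(CO)8 (5 mol%), 3-hydroxypyridine (10 mol%), BnOH (5 equiv), CO (40 bar), THF, 60 °C
Reagents that add atoms: benzyl alcohol, OCc1ccccc1
Why: Cobalt-catalysed alkoxycarbonylation of a terminal epoxide with a primary alcohol in excess, the established form of the reaction used in steps 2 and 3. The cobaltate attacks the ring CH2 of 13, so the stereocentre is carried into 14 unchanged and keeps the descriptor (R).

Step 8
Reactants: 12 2,4-bis(benzyloxy)-6-[(R)-2-({(R)-3-{[(S)-3-(benzyloxy)butanoyl]oxy}butanoyl}oxy)propyl]benzoic acid; 14 benzyl (R)-4-(benzyloxy)-3-hydroxybutanoate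
Product: 16 benzyl (R)-4-(benzyloxy)-3-({2,4-bis(benzyloxy)-6-[(R)-2-({(R)-3-{[(S)-3-(benzyloxy)butanoyl]oxy}butanoyl}oxy)propyl]benzoyl}oxy)butanoate, via acid chloride 15 (not isolated)
Conditions: (COCl)2, DMF (cat.), CH2Cl2, 0 °C → rt, evaporate; then 14, Et3N, DMAP, CH2Cl2, 0 → 40 °C
Reagents that add atoms: oxalyl chloride, O=C(Cl)C(=O)Cl (supplies only the chlorine of 15)
Why: Acylation of a secondary alcohol by an aroyl chloride under DMAP catalysis, as in the preparation of mesitoate esters from 2,6-disubstituted benzoyl chlorides. The electron-rich ring helps ionisation towards the acylpyridinium ion, and the carbinol centre of 14 is acylated with retention.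

Step 9
Reactants: 16 benzyl (R)-4-(benzyloxy)-3-({2,4-bis(benzyloxy)-6-[(R)-2-({(R)-3-{[(S)-3-(benzyloxy)butanoyl]oxy}butanoyl}oxy)propyl]benzoyl}oxy)butanoate
Product: 17 target
Conditions: H2 (1 atm), Pd(OH)2/C, EtOAc, rt; filtration and evaporation below 30 °C
Reagents that add atoms: none
Why: Hydrogenolysis of two aryl benzyl ethers, two alkyl benzyl ethers and one benzyl ester under neutral, aprotic conditions, which should avoid acyl migration to the freed primary hydroxyl, lactonisation of the 4-hydroxy acid and elimination. None of the four stereocentres is benzylic, so none is at risk.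

## Compound list

1 | 1-bromo-3,5-bis(benzyloxy)benzene | Brc1cc(OCc2ccccc2)cc(OCc2ccccc2)c1 | starting material
2 | (R)-propylene oxide | C[C@@H]1CO1 | starting material
3 | [3,5-bis(benzyloxy)phenyl]magnesium bromide | Br[Mg]c1cc(OCc2ccccc2)cc(OCc2ccccc2)c1 | intermediate (not isolated)
4 | (R)-1-[3,5-bis(benzyloxy)phenyl]propan-2-ol | O[C@H](C)Cc1cc(OCc2ccccc2)cc(OCc2ccccc2)c1 | intermediate
5 | carbon monoxide | [C-]#[O+] | starting material
6 | (R)-1-[3,5-bis(benzyloxy)phenyl]propan-2-yl (R)-3-hydroxybutanoate | C[C@@H](O)CC(=O)O[C@H](C)Cc1cc(OCc2ccccc2)cc(OCc2ccccc2)c1 | intermediate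
7 | (S)-propylene oxide | C[C@H]1CO1 | starting material
8 | (R)-1-[3,5-bis(benzyloxy)phenyl]propan-2-yl (R)-3-{[(S)-3-hydroxybutanoyl]oxy}butanoate | C[C@H](O)CC(=O)O[C@H](C)CC(=O)O[C@H](C)Cc1cc(OCc2ccccc2)cc(OCc2ccccc2)c1 | intermediate
9 | (R)-1-[3,5-bis(benzyloxy)phenyl]propan-2-yl (R)-3-{[(S)-3-(benzyloxy)butanoyl]oxy}butanoate | C[C@H](OCc1ccccc1)CC(=O)O[C@H](C)CC(=O)O[C@H](C)Cc1cc(OCc2ccccc2)cc(OCc2ccccc2)c1 | intermediate
10 | N-{2,4-bis(benzyloxy)-6-[(R)-2-({(R)-3-{[(S)-3-(benzyloxy)butanoyl]oxy}butanoyl}oxy)propyl]benzylidene}-N-methylmethanaminium chloride | C[C@H](OCc1ccccc1)CC(=O)O[C@H](C)CC(=O)O[C@H](C)Cc1cc(OCc2ccccc2)cc(OCc2ccccc2)c1C=[N+](C)C.[Cl-] | intermediate (not isolated)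
11 | (R)-1-[3,5-bis(benzyloxy)-2-formylphenyl]propan-2-yl (R)-3-{[(S)-3-(benzyloxy)butanoyl]oxy}butanoate | C[C@H](OCc1ccccc1)CC(=O)O[C@H](C)CC(=O)O[C@H](C)Cc1cc(OCc2ccccc2)cc(OCc2ccccc2)c1C=O | intermediate
12 | 2,4-bis(benzyloxy)-6-[(R)-2-({(R)-3-{[(S)-3-(benzyloxy)butanoyl]oxy}butanoyl}oxy)propyl]benzoic acid | C[C@H](OCc1ccccc1)CC(=O)O[C@H](C)CC(=O)O[C@H](C)Cc1cc(OCc2ccccc2)cc(OCc2ccccc2)c1C(=O)O | intermediate
13 | (R)-benzyl glycidyl ether [(R)-2-(benzyloxymethyl)oxirane] | c1ccccc1COC[C@H]1CO1 | starting material
14 | benzyl (R)-4-(benzyloxy)-3-hydroxybutanoate | O[C@@H](COCc1ccccc1)CC(=O)OCc1ccccc1 | intermediate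
15 | 2,4-bis(benzyloxy)-6-[(R)-2-({(R)-3-{[(S)-3-(benzyloxy)butanoyl]oxy}butanoyl}oxy)propyl]benzoyl chloride | C[C@H](OCc1ccccc1)CC(=O)O[C@H](C)CC(=O)O[C@H](C)Cc1cc(OCc2ccccc2)cc(OCc2ccccc2)c1C(Cl)=O | intermediate (not isolated)
16 | benzyl (R)-4-(benzyloxy)-3-({2,4-bis(benzyloxy)-6-[(R)-2-({(R)-3-{[(S)-3-(benzyloxy)butanoyl]oxy}butanoyl}oxy)propyl]benzoyl}oxy)butanoate | C[C@H](OCc1ccccc1)CC(=O)O[C@H](C)CC(=O)O[C@H](C)Cc1cc(OCc2ccccc2)cc(OCc2ccccc2)c1C(=O)O[C@@H](COCc1ccccc1)CC(=O)OCc1ccccc1 | intermediate
17 | target | C[C@H](O)CC(=O)O[C@H](C)CC(=O)O[C@H](C)Cc1cc(O)cc(O)c1C(=O)O[C@@H](CO)CC(=O)O | target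

## Step count and least certain steps

Total: 9 steps. Longest linear sequence: 8 steps (steps 1 to 6, 8 and 9); step 7 is a one-step branch.

**Step 2 (key step).** The most likely failure is slow acyl transfer to the hindered secondary hydroxyl of 4. The acyl intermediate would then be consumed by ring closure onto its own β-hydroxyl or by chain growth with further epoxide, without acylating 4. Over-insertion at the new hydroxyl and isomerisation of the epoxide by the cobalt hydride are lesser risks. Fallback by known chemistry, from 4: carbodiimide esterification (EDC·HCl, DMAP cat., CH2Cl2, 0 °C) with the known acid (R)-3-[(tert-butyldimethylsilyl)oxy]butanoic acid F1 should give (R)-1-[3,5-bis(benzyloxy)phenyl]propan-2-yl (R)-3-[(tert-butyldimethylsilyl)oxy]butanoate F2. Desilylation with HF·pyridine in THF then returns to the route at 6.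

**Step 3.** The same failure applies, aggravated because the hydroxyl of 6 is a weaker nucleophile and is of the same kind as the hydroxyl of 8, so over-insertion is limited only by stoichiometry. Ester exchange between chains at 60 °C is a further risk. Fallback by known chemistry, from 6: esterification (EDC·HCl, DMAP cat., CH2Cl2, 0 °C) with the known acid (S)-3-(benzyloxy)butanoic acid F3 returns to the route directly at 9, so step 4 is not needed.

**Step 8.** Acyl substitution at the di-ortho-substituted carbonyl may be slow enough that amine-induced elimination in 14 or in the β-acyloxy esters of the chain competes. Fallback, from 12: the bond is formed at the alkyl carbon instead. (S)-Benzyl glycidyl ether F4, carbonylated as in step 7, should give benzyl (S)-4-(benzyloxy)-3-hydroxybutanoate F5. Mitsunobu esterification of 12 with F5 (PPh3, DIAD, toluene, 0 °C) makes the carboxylate the nucleophile, is indifferent to hindrance at the acyl carbon, and proceeds with inversion, returning to the route at 16. Its own risk is dehydration of the activated β-hydroxy ester.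

**Step 5.** Substitution may occur between the two benzyloxy groups, or the branched side chain may slow attack at the wanted position so that forcing conditions begin to cleave benzyl ethers. Fallback, from 9: bromination with NBS in MeCN at 0 °C, which goes para to an alkoxy group, should give (R)-1-[3,5-bis(benzyloxy)-2-bromophenyl]propan-2-yl (R)-3-{[(S)-3-(benzyloxy)butanoyl]oxy}butanoate F6. Palladium-catalysed formylation (Pd(OAc)2, di(1-adamantyl)-n-butylphosphine, CO/H2 1:1 at 5 bar, TMEDA, toluene, 100 °C; oxidative addition to zerovalent palladium, CO insertion, hydrogenolysis of the acyl complex of divalent palladium) returns to the route at 11.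

**Step 7.** With the bulkier and less nucleophilic benzyl alcohol the acyl transfer may be slower than with methanol, so that isomerisation of the epoxide by the cobalt hydride or oligomer formation takes over. Fallback by the chiral-pool route:
- dimethyl (R)-malate F7 is reduced at the ester next to the hydroxyl (BH3·SMe2, NaBH4 5 mol%, THF) to methyl (R)-3,4-dihydroxybutanoate F8;
- the primary hydroxyl is benzylated through the stannylene acetal (Bu2SnO, toluene, reflux; then BnBr, Bu4NI) to methyl (R)-4-(benzyloxy)-3-hydroxybutanoate F9;
- titanate-catalysed ester exchange (Ti(OiPr)4 cat., BnOH, 90 °C) returns to the route at 14.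

## Further compounds

F1 | step 2 | (R)-3-[(tert-butyldimethylsilyl)oxy]butanoic acid | C[C@@H](O[Si](C)(C)C(C)(C)C)CC(=O)O
F2 | step 2 | (R)-1-[3,5-bis(benzyloxy)phenyl]propan-2-yl (R)-3-[(tert-butyldimethylsilyl)oxy]butanoate | C[C@@H](O[Si](C)(C)C(C)(C)C)CC(=O)O[C@H](C)Cc1cc(OCc2ccccc2)cc(OCc2ccccc2)c1
F3 | step 3 | (S)-3-(benzyloxy)butanoic acid | C[C@H](OCc1ccccc1)CC(=O)O
F4 | step 8 | (S)-benzyl glycidyl ether | c1ccccc1COC[C@@H]1CO1
F5 | step 8 | benzyl (S)-4-(benzyloxy)-3-hydroxybutanoate | O[C@H](COCc1ccccc1)CC(=O)OCc1ccccc1
F6 | step 5 | (R)-1-[3,5-bis(benzyloxy)-2-bromophenyl]propan-2-yl (R)-3-{[(S)-3-(benzyloxy)butanoyl]oxy}butanoate | C[C@H](OCc1ccccc1)CC(=O)O[C@H](C)CC(=O)O[C@H](C)Cc1cc(OCc2ccccc2)cc(OCc2ccccc2)c1Br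
F7 | step 7 | dimethyl (R)-malate | COC(=O)C[C@@H](O)C(=O)OC
F8 | step 7 | methyl (R)-3,4-dihydroxybutanoate | COC(=O)C[C@@H](O)CO
F9 | step 7 | methyl (R)-4-(benzyloxy)-3-hydroxybutanoate | COC(=O)C[C@@H](O)COCc1ccccc1
A1 | alternative 1 | trans-2,5-dimethylcyclohexane-1,4-dione (meso) | C[C@H]1CC(=O)[C@H](C)CC1=O
A2 | alternative 1 | meso-(4S,8R)-4,8-dimethyl-1,5-dioxocane-2,6-dione | C[C@H]1CC(=O)O[C@H](C)CC(=O)O1
A3 | alternative 2 | 1-methoxy-1,3-bis(trimethylsilyloxy)buta-1,3-diene | COC(O[Si](C)(C)C)=CC(=C)O[Si](C)(C)C
A4 | alternative 2 | benzyl (R)-4-(benzyloxy)-3-{[(R)-5-({(R)-3-{[(S)-3-(benzyloxy)butanoyl]oxy}butanoyl}oxy)hex-2-ynoyl]oxy}butanoate | C[C@H](OCc1ccccc1)CC(=O)O[C@H](C)CC(=O)O[C@H](C)CC#CC(=O)O[C@@H](COCc1ccccc1)CC(=O)OCc1ccccc1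
A5 | alternative 2 | tribenzyl-protected target (benzyl ester, two aliphatic benzyl ethers, free phenols) | C[C@H](OCc1ccccc1)CC(=O)O[C@H](C)CC(=O)O[C@H](C)Cc1cc(O)cc(O)c1C(=O)O[C@@H](COCc1ccccc1)CC(=O)OCc1ccccc1
A6 | alternative 3 | 3,5-bis(benzyloxy)benzyne | C1(OCc2ccccc2)=CC(OCc2ccccc2)=CC#C1
A7 | alternative 3 | 3,5-bis(benzyloxy)-2-iodophenyl trifluoromethanesulfonate | FC(F)(F)S(=O)(=O)Oc1cc(OCc2ccccc2)cc(OCc2ccccc2)c1I
A8 | alternative 3 | [(R)-3-(tert-butyldimethylsilyloxy)-1-methoxybut-1-enyloxy]trimethylsilane | C[C@@H](O[Si](C)(C)C(C)(C)C)C=C(OC)O[Si](C)(C)C
A9 | alternative 3 | 3,5-bis(benzyloxy)-8-[(R)-1-(tert-butyldimethylsilyloxy)ethyl]bicyclo[4.2.0]octa-1,3,5-trien-7-one (both epimers at C8) | O=C1C([C@@H](C)O[Si](C)(C)C(C)(C)C)c2cc(OCc3ccccc3)cc(OCc3ccccc3)c12
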